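**Plan**
- Retrosynthesis: the 4-OH is traced back (C4–O inversion) to the 2,4-cis alcohol and then to the C4 ketone. The pyranone is cut at C4–C4a and O1–C8a, giving an o-lithio-fluoroarene and a 4-aryl-β-lactone. C8–prenyl is cut to a directed metalation, and the lactone C3–C2 bond to an aldol.
- Forward: the A ring is silylated and prenylated; the racemic β-lactone is made from the aldehyde. The four-membered lactone ring (O1, C2, C3, C4) is then expanded in one pot to the six-membered pyranone by insertion of C4a and C8a into its acyl–oxygen bond.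
- Enabling feature: O1–C2(aryl)–C3H2–C4(=O) of the pyran ring is a ring-opened 4-aryl-β-lactone. C4a and C8a are adjacent A-ring carbons that can carry Li and F, and the C4 ketone formed ortho to C8a–F activates it for substitution. F sits next to the C8 prenyl, so only the 8-prenyl isomer can form.
- Stereochemistry: C2 is left racemic through the ring expansion. Ru–TsDPEN transfer hydrogenation with dynamic kinetic resolution sets both centres (2S,4S, cis), and a Mitsunobu inversion at C4 gives the 2,4-trans (2S,4R) target.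
- Protection: two aryl TIPS ethers, removed last with fluoride.

Key step: step 4

Remark: the flavanone C2 centre opens and recloses under base (retro-oxa-Michael), so it is deliberately set only in step 5; compound 6 is taken as a catalogue item (otherwise one silylation of 4-hydroxybenzaldehyde).

**Step 1**
Reactants: 1 3-fluoro-5-methoxyphenol
Product: 2 (3-fluoro-5-methoxyphenoxy)triisopropylsilane
Conditions: TIPSCl, imidazole, DMF, rt
Reagents that add atoms: chlorotriisopropylsilane (TIPSCl), CC(C)[Si](Cl)(C(C)C)C(C)C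
Why: Imidazole-assisted silylation of a phenol; TIPS is bulky and weakly coordinating, so it should shield its neighbours in the later lithiations and come off with fluoride at the end.

**Step 2**
Reactants: 2 (3-fluoro-5-methoxyphenoxy)triisopropylsilane; 3 1-bromo-3-methylbut-2-ene (prenyl bromide)
Product: 5 [3-fluoro-5-methoxy-4-(3-methylbut-2-en-1-yl)phenoxy]triisopropylsilane, via aryllithium 4 (not isolated)
Conditions: n-BuLi, THF, −78 °C; then CuBr·SMe2 (10 mol%), 3, −78 → −40 °C
Reagents that add atoms: none
Why: Directed ortho-metalation should take the proton between F and OMe (most acidic, two coordinating neighbours, the other sites shielded by OTIPS), and copper-catalysed allylation of the aryllithium at the primary carbon of prenyl bromide installs the prenyl group.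

**Step 3**
Reactants: 6 4-(triisopropylsilyloxy)benzaldehyde; 7 S-phenyl ethanethioate
Product: 10 rac-4-[4-(triisopropylsilyloxy)phenyl]oxetan-2-one, via lithium thioester enolate 8 (not isolated), via lithium aldolate 9 (not isolated)
Conditions: LDA, THF, −78 °C; then 6, −78 → 0 °C; cold NH4Cl work-up, used promptly
Reagents that add atoms: none
Why: Thioester-enolate aldol addition followed by lactonisation, in which the aldolate displaces thiophenoxide at the acyl carbon (4-exo-trig); the new centre is formed racemic on purpose.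

**Step 4**
Reactants: 5 [3-fluoro-5-methoxy-4-(3-methylbut-2-en-1-yl)phenoxy]triisopropylsilane; 10 rac-4-[4-(triisopropylsilyloxy)phenyl]oxetan-2-one
Product: 13 rac-7-methoxy-8-(3-methylbut-2-en-1-yl)-5-(triisopropylsilyloxy)-2-[4-(triisopropylsilyloxy)phenyl]-2,3-dihydro-4H-chromen-4-one, via aryllithium 11 (not isolated), via lithium oxido ketone 12 (not isolated)
Conditions: s-BuLi, PMDTA, THF, −78 °C; then 10, −78 °C; then DMPU, −78 °C → rt (40 °C if needed); AcOH quench
Reagents that add atoms: none
Why: Proposed new method: s-BuLi/PMDTA should remove the only proton next to fluorine in 5 (more acidic than the one between OMe and OTIPS) to give 11, which adds to the strained lactone carbonyl of 10; collapse of the tetrahedral intermediate with acyl–O cleavage gives the β-oxido ketone 12, whose alkoxide (the former lactone oxygen) then attacks C8a, now activated by the ortho C4 ketone, and expels fluoride, so that the C4a–C8a edge of the arene is inserted into the acyl–oxygen bond and the four-membered ring (O1, C2, C3, C4) becomes the six-membered pyranone. The closest known reaction types are the acylation of organolithiums by β-lactones to β-hydroxy ketones, the intramolecular SNAr of alkoxides onto o-fluoroaryl ketones, and the two-atom ring expansion of cyclic ureas by formal aryne insertion into N–C(O). The one ring closed is the pyranone, by 6-exo-trig addition–elimination (SNAr) at C8a. No stereocentre is set: C2 is carried over racemic from 10 and is fixed in step 5. The step needs acyl rather than benzylic alkyl–O attack on 10 and a single addition (hard aryllithium at −78 °C, hindered 2,6-disubstituted ketone), acylation before LiF loss from 11 (kept at −78 °C), and SNAr ahead of retro-aldol or dehydration of 12 (DMPU frees the alkoxide); the fluorine next to the prenyl group fixes O1 at C8a, so no 6-prenyl isomer can form.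

**Step 5**
Reactants: 13 rac-7-methoxy-8-(3-methylbut-2-en-1-yl)-5-(triisopropylsilyloxy)-2-[4-(triisopropylsilyloxy)phenyl]-2,3-dihydro-4H-chromen-4-one
Product: 14 (2S,4S)-7-methoxy-8-(3-methylbut-2-en-1-yl)-5-(triisopropylsilyloxy)-2-[4-(triisopropylsilyloxy)phenyl]-3,4-dihydro-2H-chromen-4-ol (2,4-cis)
Conditions: RuCl[(S,S)-TsDPEN](p-cymene) (cat.), HCO2H, DBU, MeCN, 40 °C
Reagents that add atoms: none
Why: Asymmetric transfer hydrogenation with dynamic kinetic resolution: DBU racemises C2 through reversible retro-oxa-Michael opening, and the (S,S)-catalyst should deliver hydride to give the 4S carbinol only from the (2S)-ketone (axial delivery, 2-aryl equatorial), so the catalyst sets C4 and the matched pairing sets C2, giving the cis alcohol.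

**Step 6**
Reactants: 14 (2S,4S)-cis alcohol
Product: 15 (2S,4R)-7-methoxy-8-(3-methylbut-2-en-1-yl)-5-(triisopropylsilyloxy)-2-[4-(triisopropylsilyloxy)phenyl]-3,4-dihydro-2H-chromen-4-yl 4-nitrobenzoate (2,4-trans)
Conditions: 4-nitrobenzoic acid, PPh3, DIAD, toluene/THF, 0 °C → rt
Reagents that add atoms: 4-nitrobenzoic acid, O=C(O)c1ccc(cc1)[N+](=O)[O-]
Why: Mitsunobu reaction, in which the carboxylate displaces the alkoxyphosphonium with inversion at C4 (S → R); any ionisation through the stabilised benzylic cation should be captured axially and lead to the same trans ester.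

**Step 7**
Reactants: 15 (2S,4R)-4-nitrobenzoate
Product: 16 (2S,4R)-7-methoxy-8-(3-methylbut-2-en-1-yl)-5-(triisopropylsilyloxy)-2-[4-(triisopropylsilyloxy)phenyl]-3,4-dihydro-2H-chromen-4-ol (2,4-trans)
Conditions: LiOH·H2O, THF/H2O, 0 °C; pH 7 work-up
Reagents that add atoms: none
Why: Saponification by acyl–oxygen cleavage leaves the C4–O bond and its configuration untouched; the aqueous medium and the still-silylated 5-oxygen should prevent quinone-methide formation and ether formation at C4.

**Step 8**
Reactants: 16 (2S,4R)-bis-TIPS trans alcohol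
Product: 17 (2S,4R)-2-(4-hydroxyphenyl)-7-methoxy-8-(3-methylbut-2-en-1-yl)-3,4-dihydro-2H-chromene-4,5-diol (4,5,4'-trihydroxy-7-methoxy-8-prenylflavan)
Conditions: TBAF, AcOH, THF, 0 °C; neutral work-up
Reagents that add atoms: none
Why: Fluoride cleaves both aryl silyl ethers (Si–F bond formation) under buffered conditions that should leave the benzylic 4-OH, the prenyl group and both stereocentres intact.

**Compound list**
1 | 3-fluoro-5-methoxyphenol | COc1cc(O)cc(F)c1 | starting material
2 | (3-fluoro-5-methoxyphenoxy)triisopropylsilane | COc1cc(F)cc(O[Si](C(C)C)(C(C)C)C(C)C)c1 | intermediate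
3 | 1-bromo-3-methylbut-2-ene (prenyl bromide) | CC(C)=CCBr | starting material
4 | [2-fluoro-6-methoxy-4-(triisopropylsilyloxy)phenyl]lithium | [Li]c1c(F)cc(O[Si](C(C)C)(C(C)C)C(C)C)cc1OC | intermediate (not isolated)
5 | [3-fluoro-5-methoxy-4-(3-methylbut-2-en-1-yl)phenoxy]triisopropylsilane | COc1cc(O[Si](C(C)C)(C(C)C)C(C)C)cc(F)c1CC=C(C)C | intermediate
6 | 4-(triisopropylsilyloxy)benzaldehyde | O=Cc1ccc(O[Si](C(C)C)(C(C)C)C(C)C)cc1 | starting material
7 | S-phenyl ethanethioate | CC(=O)Sc1ccccc1 | starting material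
8 | lithium 1-(phenylsulfanyl)ethen-1-olate | [Li]OC(=C)Sc1ccccc1 | intermediate (not isolated)
9 | lithium 3-oxo-3-(phenylsulfanyl)-1-[4-(triisopropylsilyloxy)phenyl]propan-1-olate (racemic) | [Li]OC(CC(=O)Sc1ccccc1)c1ccc(O[Si](C(C)C)(C(C)C)C(C)C)cc1 | intermediate (not isolated)
10 | rac-4-[4-(triisopropylsilyloxy)phenyl]oxetan-2-one | O=C1CC(O1)c1ccc(O[Si](C(C)C)(C(C)C)C(C)C)cc1 | intermediate
11 | [2-fluoro-4-methoxy-3-(3-methylbut-2-en-1-yl)-6-(triisopropylsilyloxy)phenyl]lithium | COc1cc(O[Si](C(C)C)(C(C)C)C(C)C)c([Li])c(F)c1CC=C(C)C | intermediate (not isolated)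
12 | lithium 3-[2-fluoro-4-methoxy-3-(3-methylbut-2-en-1-yl)-6-(triisopropylsilyloxy)phenyl]-3-oxo-1-[4-(triisopropylsilyloxy)phenyl]propan-1-olate (racemic) | [Li]OC(CC(=O)c1c(F)c(CC=C(C)C)c(OC)cc1O[Si](C(C)C)(C(C)C)C(C)C)c1ccc(O[Si](C(C)C)(C(C)C)C(C)C)cc1 | intermediate (not isolated)
13 | rac-7-methoxy-8-(3-methylbut-2-en-1-yl)-5-(triisopropylsilyloxy)-2-[4-(triisopropylsilyloxy)phenyl]-2,3-dihydro-4H-chromen-4-one | COc1cc(O[Si](C(C)C)(C(C)C)C(C)C)c2c(c1CC=C(C)C)OC(c1ccc(O[Si](C(C)C)(C(C)C)C(C)C)cc1)CC2=O | intermediate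
14 | (2S,4S)-7-methoxy-8-(3-methylbut-2-en-1-yl)-5-(triisopropylsilyloxy)-2-[4-(triisopropylsilyloxy)phenyl]-3,4-dihydro-2H-chromen-4-ol (2,4-cis) | COc1cc(O[Si](C(C)C)(C(C)C)C(C)C)c2c(c1CC=C(C)C)O[C@H](c1ccc(O[Si](C(C)C)(C(C)C)C(C)C)cc1)C[C@@H]2O | intermediate
15 | (2S,4R)-7-methoxy-8-(3-methylbut-2-en-1-yl)-5-(triisopropylsilyloxy)-2-[4-(triisopropylsilyloxy)phenyl]-3,4-dihydro-2H-chromen-4-yl 4-nitrobenzoate (2,4-trans) | COc1cc(O[Si](C(C)C)(C(C)C)C(C)C)c2c(c1CC=C(C)C)O[C@H](c1ccc(O[Si](C(C)C)(C(C)C)C(C)C)cc1)C[C@H]2OC(=O)c1ccc(cc1)[N+](=O)[O-] | intermediate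
16 | (2S,4R)-7-methoxy-8-(3-methylbut-2-en-1-yl)-5-(triisopropylsilyloxy)-2-[4-(triisopropylsilyloxy)phenyl]-3,4-dihydro-2H-chromen-4-ol (2,4-trans) | COc1cc(O[Si](C(C)C)(C(C)C)C(C)C)c2c(c1CC=C(C)C)O[C@H](c1ccc(O[Si](C(C)C)(C(C)C)C(C)C)cc1)C[C@H]2O | intermediate
17 | (2S,4R)-2-(4-hydroxyphenyl)-7-methoxy-8-(3-methylbut-2-en-1-yl)-3,4-dihydro-2H-chromene-4,5-diol | COc1cc(O)c2c(c1CC=C(C)C)O[C@H](c1ccc(O)cc1)C[C@H]2O | target

**Count**
Total steps: 8. Longest linear sequence: 7 steps (1, 2, 4, 5, 6, 7, 8); step 3 is a one-step branch.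

**Steps most likely to fail**

Step 4 (proposed new method). The aryllithium 11 may lose LiF to an aryne before it is acylated, s-BuLi may attack the allylic/benzylic CH2 of the prenyl group, or the fluoride displacement may be slow enough for 12 to undergo retro-aldol cleavage or dehydration. The fallback uses known chemistry and builds the pyranone by oxa-Michael closure with late prenylation; it sets out from aldehyde 6 and comes back at 13. Aldehyde 6 is condensed with commercial 1-(2,6-dihydroxy-4-methoxyphenyl)ethanone (pyrrolidine, EtOH, 60 °C; aldol condensation then 6-endo oxa-Michael addition, the two hydroxyls being equivalent by symmetry) to give rac-5-hydroxy-7-methoxy-2-[4-(triisopropylsilyloxy)phenyl]-2,3-dihydro-4H-chromen-4-one F1. The chelated 5-OH is etherified with 3-methylbut-2-en-1-ol (PPh3, DIAD) to give rac-7-methoxy-5-(3-methylbut-2-en-1-yloxy)-2-[4-(triisopropylsilyloxy)phenyl]-2,3-dihydro-4H-chromen-4-one F2. A Eu(fod)3-catalysed tandem Claisen–Cope rearrangement (CHCl3, 60 °C; O5 → C6 → C8) should then give rac-5-hydroxy-7-methoxy-8-(3-methylbut-2-en-1-yl)-2-[4-(triisopropylsilyloxy)phenyl]-2,3-dihydro-4H-chromen-4-one F3, and TIPSOTf/2,6-lutidine converts it into 13.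

Step 6. The activated alcohol may eliminate to the flav-3-ene, or the peri silyloxy group may block backside attack so that little ester forms. The fallback replaces the SN2 inversion by equilibration through the benzylic cation; it sets out from 14 and comes back at 16. Alcohol 14 is stirred with catalytic camphorsulfonic acid in wet THF at 0 °C → rt; C4 ionises to the cation stabilised by O1, the 5-oxygen and the 7-methoxy group, and water should return mainly from the axial direction to give the trans alcohol 16. Remaining 14 is separated and resubmitted.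

Step 5. Hydride transfer may be slowed by the peri silyloxy group, racemisation of C2 may lag behind reduction (loss of enantiomeric purity), or the ring-opened chalcone may be reduced. The fallback separates reduction from resolution; it sets out from 13 and comes back at 14. Ketone 13 is reduced with NaBH4 (MeOH/THF, 0 °C; axial hydride delivery) to rac-(2S*,4S*)-7-methoxy-8-(3-methylbut-2-en-1-yl)-5-(triisopropylsilyloxy)-2-[4-(triisopropylsilyloxy)phenyl]-3,4-dihydro-2H-chromen-4-ol F4. A lipase-catalysed acylation (Burkholderia cepacia lipase, vinyl acetate, MTBE, 30 °C) should then convert the (4R)-enantiomer into (2R,4R)-7-methoxy-8-(3-methylbut-2-en-1-yl)-5-(triisopropylsilyloxy)-2-[4-(triisopropylsilyloxy)phenyl]-3,4-dihydro-2H-chromen-4-yl acetate F5 and leave 14, which is separated by chromatography.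

**Further compounds**
F1 | step 4 | rac-5-hydroxy-7-methoxy-2-[4-(triisopropylsilyloxy)phenyl]-2,3-dihydro-4H-chromen-4-one | COc1cc(O)c2c(c1)OC(c1ccc(O[Si](C(C)C)(C(C)C)C(C)C)cc1)CC2=O
F2 | step 4 | rac-7-methoxy-5-(3-methylbut-2-en-1-yloxy)-2-[4-(triisopropylsilyloxy)phenyl]-2,3-dihydro-4H-chromen-4-one | COc1cc(OCC=C(C)C)c2c(c1)OC(c1ccc(O[Si](C(C)C)(C(C)C)C(C)C)cc1)CC2=O
F3 | step 4 | rac-5-hydroxy-7-methoxy-8-(3-methylbut-2-en-1-yl)-2-[4-(triisopropylsilyloxy)phenyl]-2,3-dihydro-4H-chromen-4-one | COc1cc(O)c2c(c1CC=C(C)C)OC(c1ccc(O[Si](C(C)C)(C(C)C)C(C)C)cc1)CC2=O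
F0 | step 6 | none | none
F4 | step 5 | rac-(2S*,4S*)-7-methoxy-8-(3-methylbut-2-en-1-yl)-5-(triisopropylsilyloxy)-2-[4-(triisopropylsilyloxy)phenyl]-3,4-dihydro-2H-chromen-4-ol (2,4-cis racemate) | COc1cc(O[Si](C(C)C)(C(C)C)C(C)C)c2c(c1CC=C(C)C)OC(c1ccc(O[Si](C(C)C)(C(C)C)C(C)C)cc1)CC2O
F5 | step 5 | (2R,4R)-7-methoxy-8-(3-methylbut-2-en-1-yl)-5-(triisopropylsilyloxy)-2-[4-(triisopropylsilyloxy)phenyl]-3,4-dihydro-2H-chromen-4-yl acetate | COc1cc(O[Si](C(C)C)(C(C)C)C(C)C)c2c(c1CC=C(C)C)O[C@@H](c1ccc(O[Si](C(C)C)(C(C)C)C(C)C)cc1)C[C@H]2OC(C)=O
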